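## Retrosynthetic overview

1. The target, 2-(5-hexadecylfuran-2-yl)acetic acid, has one ring (the furan), and it is formed last.
2. The furan C–O bond and the CH2–CO2H bond are disconnected together, giving henicos-1-yn-5-one and CO2 (proposed new carboxylative cycloisomerisation).
3. The ketone C(O)–C16 bond is disconnected to N-methoxy-N-methylpent-4-ynamide and hexadecylmagnesium bromide.
4. The Weinreb amide comes from pent-4-ynoic acid and MeNHOMe·HCl; the Grignard reagent comes from 1-bromohexadecane.

Assumption: the target has no stereocentre and no stereogenic double bond, so "single enantiomer" is taken to mean the achiral compound as drawn, and no stereocontrol is needed.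

## Route

**Step 1**
Reactants: 1, pent-4-ynoic acid; 2, N,O-dimethylhydroxylamine hydrochloride
Product: 3, N-methoxy-N-methylpent-4-ynamide
Conditions: CDI (1.1 equiv), CH2Cl2, 0 °C → rt, 1 h; then 2 (1.2 equiv), rt, 12 h
Reagents that add atoms: none other than reactant 2 (N,O-dimethylhydroxylamine hydrochloride, CNOC.Cl)
Why: Weinreb amide synthesis by acyl-imidazolide formation and aminolysis; the terminal alkyne is inert to CDI and the amine.

**Step 2**
Reactants: 4, 1-bromohexadecane
Product: 5, hexadecylmagnesium bromide (about 0.5 M in THF, titrated, used directly)
Conditions: Mg turnings (1.3 equiv), cat. I2, THF, 40–65 °C, slow addition, 2 h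
Reagents that add atoms: magnesium, [Mg]
Why: Grignard formation by Mg insertion into an unhindered primary C–Br bond; slow addition at moderate dilution limits Wurtz homocoupling.

**Step 3**
Reactants: 3, N-methoxy-N-methylpent-4-ynamide; 5, hexadecylmagnesium bromide
Product: 6, henicos-1-yn-5-one, HC≡C–CH2CH2–C(=O)–C16H33
Conditions: 5 (2.3 equiv), THF, 0 °C; 3 added dropwise (inverse addition); 0 °C → rt, 2 h; sat. aq NH4Cl
Reagents that add atoms: none
Why: Weinreb ketone synthesis, in which the Mg-chelated tetrahedral intermediate stops over-addition; one equivalent of 5 is sacrificed to the acetylenic C–H (restored on quench), and inverse addition keeps the alkyl Grignard in excess so the alkynyl-Mg species does not compete for the amide.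

**Step 4**
Reactants: 6, henicos-1-yn-5-one; 7, carbon dioxide
Product: 8, 2-(5-hexadecylfuran-2-yl)acetic acid (target)
Conditions: AgOAc (10 mol %), Cs2CO3 (2.0 equiv), CO2 (1 atm, balloon), dry DMF, 50 °C, 12 h, then 80 °C, 6 h under CO2; then cold 1 M HCl to pH 3, 0 °C
Reagents that add atoms: carbon dioxide (7), O=C=O
Why: Proposed new method: redox-neutral Ag(I)-catalysed carboxylative cycloisomerisation of an alk-4-yn-1-one with CO2. Ag(I)/Cs2CO3 converts the terminal C–H into a silver acetylide that inserts CO2 to give the cesium ynoate. The ketone enol(ate) oxygen then attacks this electron-poor, Ag-π-activated internal alkyne 5-exo-dig at the carbon β to the carboxylate (oxa-Michael), and the resulting 2-(carboxylatomethylidene)-2,3-dihydrofuran tautomerises irreversibly to the aromatic furan-2-acetate, which pulls the reversible carboxylation forward. The closest known reaction types are Ag(I)/Cs2CO3 C–H carboxylation of terminal alkynes with CO2, the base- or coinage-metal-mediated cycloisomerisation of alk-4-yn-1-ones to 2-methylfurans, and Ag-mediated CO2-incorporating cyclisations of alkynyl ketones that carboxylate the enolate carbon and give lactones. No stereocentre is formed.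

## Compound list

1 | pent-4-ynoic acid | C#CCCC(=O)O | starting material
2 | N,O-dimethylhydroxylamine hydrochloride | CNOC.Cl | starting material
3 | N-methoxy-N-methylpent-4-ynamide | C#CCCC(=O)N(C)OC | intermediate
4 | 1-bromohexadecane | CCCCCCCCCCCCCCCCBr | starting material
5 | hexadecylmagnesium bromide | CCCCCCCCCCCCCCCC[Mg]Br | intermediate
6 | henicos-1-yn-5-one | C#CCCC(=O)CCCCCCCCCCCCCCCC | intermediate
7 | carbon dioxide | O=C=O | starting material
8 | 2-(5-hexadecylfuran-2-yl)acetic acid | CCCCCCCCCCCCCCCCc1ccc(CC(=O)O)o1 | target

## Summary

Total step count: 4.
Longest linear sequence: 3 steps (1 → 3 → 4, or 2 → 3 → 4).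

Three steps most likely to fail:

1. **Step 4 (proposed new step).** The risks are cycloisomerisation outrunning carboxylation (giving 2-hexadecyl-5-methylfuran), stalling at the ynoate salt, or decarboxylation back to 6 at 80 °C.
   Fallback (known chemistry): PdI2/KI-catalysed oxidative cyclisation–methoxycarbonylation of 6 (CO/air, MeOH, 70 °C) to the 2-methoxy-5-(methoxycarbonylmethylidene)tetrahydrofuran. Acid-catalysed loss of MeOH (cat. TsOH) then gives methyl 2-(5-hexadecylfuran-2-yl)acetate, and LiOH in THF/H2O gives 8.

2. **Step 3.** The risks are the acidic alkyne C–H consuming Grignard, alkynyl-Mg adding to the amide, and separation of 6 from hexadecane.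
   Fallback: an acetoacetic-ester-type route. Methyl 3-oxononadecanoate (from heptadecanoyl chloride and Meldrum's acid, then MeOH) is C-alkylated with propargyl bromide (K2CO3, acetone) and decarboxylated under Krapcho conditions (LiCl, wet DMSO, 130 °C) to give 6 with no organometallic near the alkyne.

3. **Step 2.** The risks are Wurtz coupling to dotriacontane and a low or poorly soluble Grignard titre.
   Fallback: avoid the C16 organometallic altogether. Commercial octadecan-2-one is converted to its N,N-dimethylhydrazone and metalated at the methyl group (n-BuLi, THF, −78 °C). Alkylation with 3-bromo-1-(trimethylsilyl)propyne, hydrazone hydrolysis and K2CO3/MeOH desilylation then give 6.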